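Retrosynthesis: acredinone A is a masked dimer of one benzophenone, (2,6-dimethoxyphenyl)(2-hydroxy-5-methoxy-4-methylphenyl) ketone; the five-membered ring of the indenone is cut at C-1–C-7a and at C-2–C-3.
This leaves benzophenone 5 (right half, C-3 still a ketone carbon) and ynamide 17, the same benzophenone carrying the C-2/C-1 alkyne on its corresponding ortho carbon, with the N-bearing alkyne carbon as a masked C-1 carbonyl.
Enabling feature: C-3 is a diaryl ketone carbon whose only ortho C–H in either aryl ring is C-7a (the other three ortho positions carry oxygen), so ketone-directed C–H metalation has a single possible site.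
Forward: phenol 1 → MOM ether 2 → (ortho-lithiation, acylation) benzophenone 5; separately 1 → (ortho-formylation) salicylaldehyde 7 → MOM ether 8 → iodo aldehyde 11 → iodo ketone 15 → ynamide 17. A rhodium-catalysed (3+2) annulation of 5 with 17 closes the five-membered ring as amino-indenol 18; aqueous acid then hydrolyses the ene-sulfonamide, dehydrates to the indenone and removes both MOM groups.
Stereochemistry: the target has no stereocentre; the carbinol centres of 14, 18 and 19 form as racemates and are erased by oxidation (step 7) and by the hydrolysis–dehydration (step 10).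

Key step: step 9

Remark: the target SMILES defines no stereocentre and no axis, so the hindered aryl–indenone and aryl–carbonyl axes are treated as configurationally undefined; 4-methoxy-3-methylphenol (1) and the terminal ynamide N-ethynyl-N,4-dimethylbenzenesulfonamide (16) are taken to be catalogue compounds.

Step 1
Reactants: 1 4-methoxy-3-methylphenol
Product: 2 1-methoxy-4-(methoxymethoxy)-2-methylbenzene
Conditions: NaH, MOMCl, THF/DMF, 0 °C → rt
Reagents that add atoms: chloromethyl methyl ether (MOMCl), COCCl
Why: Williamson-type O-alkylation of the sodium phenoxide by the α-chloro ether should install the MOM acetal, which serves as protecting group and as ortho-directing group for step 2.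

Step 2
Reactants: 2 1-methoxy-4-(methoxymethoxy)-2-methylbenzene; 3 2,6-dimethoxybenzoyl chloride
Product: 5 (2,6-dimethoxyphenyl)[5-methoxy-2-(methoxymethoxy)-4-methylphenyl]methanone, via aryllithium 4 (not isolated)
Conditions: n-BuLi, TMEDA, THF, 0 °C; then cannulated into 3, THF, −78 °C → rt
Reagents that add atoms: none
Why: Directed ortho-metalation, in which the chelating OMOM group outranks OMe and directs lithiation to its unhindered ortho carbon (the other one is buttressed by the methyl group), followed by acylation of the aryllithium under inverse addition, where the tri-ortho-substituted ketone should resist a second addition.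

Step 3
Reactants: 1 4-methoxy-3-methylphenol
Product: 7 2-hydroxy-5-methoxy-4-methylbenzaldehyde, via ortho-hydroxymethyl magnesium phenoxide 6 (not isolated)
Conditions: MgCl2, Et3N, (CH2O)n, MeCN, reflux; 1 M aq. HCl
Reagents that add atoms: formaldehyde (as paraformaldehyde), C=O
Why: Magnesium-mediated ortho-formylation of a phenol (Casnati–Skattebøl reaction), in which the magnesium phenoxide delivers formaldehyde only to a carbon ortho to oxygen, here the open one and not the one wedged between oxygen and the methyl group, and a second formaldehyde takes up hydride from the hydroxymethyl intermediate 6 (Oppenauer-type) to give the salicylaldehyde.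

Step 4
Reactants: 7 2-hydroxy-5-methoxy-4-methylbenzaldehyde
Product: 8 5-methoxy-2-(methoxymethoxy)-4-methylbenzaldehyde
Conditions: MOMCl, i-Pr2NEt, CH2Cl2, 0 °C → rt
Reagents that add atoms: chloromethyl methyl ether (MOMCl), COCCl
Why: O-alkylation of the salicylaldehyde hydroxyl by the α-chloro ether under amine-base conditions should give the MOM acetal, which blocks one ortho position of the formyl group and so leaves a single site for the metalation of step 5.

Step 5
Reactants: 8 5-methoxy-2-(methoxymethoxy)-4-methylbenzaldehyde
Product: 11 2-iodo-3-methoxy-6-(methoxymethoxy)-4-methylbenzaldehyde, via lithium amino alkoxide 9 (not isolated), via ortho-lithiated amino alkoxide 10 (not isolated)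
Conditions: HN(Me)CH2CH2NMe2, n-BuLi, THF, −20 °C; n-BuLi (3 equiv), −20 °C; I2, −78 °C → rt; H2O
Reagents that add atoms: iodine, II
Why: In situ protection of the aldehyde as a chelating α-amino alkoxide and directed ortho-lithiation should metalate the only free carbon next to it, which is also ortho to OMe (cooperative 1,3-relationship of two directing groups); iodinolysis and hydrolytic release of the aldehyde then give 11, the racemic aminal carbon being lost on work-up.

Step 6
Reactants: 11 2-iodo-3-methoxy-6-(methoxymethoxy)-4-methylbenzaldehyde; 12 1,3-dimethoxybenzene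
Product: 14 rac-(2,6-dimethoxyphenyl)[2-iodo-3-methoxy-6-(methoxymethoxy)-4-methylphenyl]methanol, via 2,6-dimethoxyphenyllithium 13 (not isolated)
Conditions: 12, n-BuLi, THF, 0 °C → rt; then 11, THF, −78 °C; H2O
Reagents that add atoms: none
Why: 1,3-Dimethoxybenzene is lithiated between its two methoxy groups (directed ortho-metalation), and this doubly stabilised aryllithium should add 1,2 to the aldehyde at −78 °C faster than it exchanges with the aryl iodide; the carbinol centre is racemic and is removed in step 7.

Step 7
Reactants: 14 rac-(2,6-dimethoxyphenyl)[2-iodo-3-methoxy-6-(methoxymethoxy)-4-methylphenyl]methanol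
Product: 15 (2,6-dimethoxyphenyl)[2-iodo-3-methoxy-6-(methoxymethoxy)-4-methylphenyl]methanone
Conditions: Dess–Martin periodinane, CH2Cl2, 0 °C → rt
Reagents that add atoms: none
Why: Dess–Martin oxidation should convert the hindered diaryl carbinol into the diaryl ketone under nearly neutral conditions that spare the MOM acetal and the aryl iodide.

Step 8
Reactants: 15 (2,6-dimethoxyphenyl)[2-iodo-3-methoxy-6-(methoxymethoxy)-4-methylphenyl]methanone; 16 N-ethynyl-N,4-dimethylbenzenesulfonamide
Product: 17 N-{[2-(2,6-dimethoxybenzoyl)-6-methoxy-3-(methoxymethoxy)-5-methylphenyl]ethynyl}-N,4-dimethylbenzenesulfonamide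
Conditions: Pd(PPh3)4 (5 mol %), CuI (10 mol %), Et3N, toluene, 50 °C, slow addition of 16
Reagents that add atoms: none
Why: Sonogashira coupling of an aryl iodide with a terminal ynamide, in which oxidative addition to zerovalent palladium is helped by the ortho carbonyl group and the copper acetylide transfers the ynamide to the arylpalladium iodide (divalent palladium) before reductive elimination.

Step 9
Reactants: 5 (2,6-dimethoxyphenyl)[5-methoxy-2-(methoxymethoxy)-4-methylphenyl]methanone; 17 N-{[2-(2,6-dimethoxybenzoyl)-6-methoxy-3-(methoxymethoxy)-5-methylphenyl]ethynyl}-N,4-dimethylbenzenesulfonamide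
Product: 18 rac-N-{2-[2-(2,6-dimethoxybenzoyl)-6-methoxy-3-(methoxymethoxy)-5-methylphenyl]-1-(2,6-dimethoxyphenyl)-1-hydroxy-4-methoxy-7-(methoxymethoxy)-5-methyl-1H-inden-3-yl}-N,4-dimethylbenzenesulfonamide
Conditions: 5 (3 equiv), [Cp*RhCl2]2 (5 mol %), AgSbF6 (20 mol %), Cu(OAc)2 (30 mol %), ClCH2CH2Cl, 100 °C
Reagents that add atoms: none
Why: Proposed new method: Cationic Cp*Rh (trivalent rhodium, from [Cp*RhCl2]2 and AgSbF6) binds the ketone oxygen of 5 and, by acetate-assisted concerted metalation–deprotonation, rhodates the one ortho C–H that the benzophenone owns (every other ortho position of both rings carries oxygen, so no site-selectivity problem arises); ynamide 17 then inserts into the aryl–Rh bond (first new C–C bond, arene carbon to the N-bearing alkyne carbon), the resulting alkenyl–rhodium adds to the coordinated C=O (second new C–C bond, aryl-bearing alkyne carbon to the ketone carbon), and protonolysis of the rhodium alkoxide by the acetic acid formed in the metalation should release 18 with no co-product and no net change of oxidation level. The closest known reaction type is the redox-neutral (3+2) carbocyclisation of aryl ketones, benzophenones included, with internal diaryl or aryl–alkyl alkynes to 1H-inden-1-ols under this catalyst system; new here are the heteroatom-substituted alkyne and the fully ortho-substituted coupling partners. The five-membered ring closes by intramolecular 1,2-addition of the alkenyl carbon to the carbonyl group, a 5-exo-trig closure that takes place inside a seven-membered oxa-rhodacycle. The selectivity that matters is the orientation of insertion: the polarisation of the ynamide (electrophilic N-bearing carbon, nucleophilic remote carbon) should send the migrating aryl group to the N-bearing carbon and rhodium to the carbon that carries the aryl group, which is also where conjugative stabilisation of the C–Rh bond and the usual preference of an aryl substituent for the metal-bound carbon place it, so three effects are expected to point the same way. The new carbinol carbon is the only stereocentre; it forms as a racemate and needs no control because step 10 turns it into an sp2 carbon. Chemoselectivity is helped by the fact that the ketone of 17 has no ortho C–H at all and by the use of 5 in excess.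

Step 10
Reactants: 18 rac-N-{2-[2-(2,6-dimethoxybenzoyl)-6-methoxy-3-(methoxymethoxy)-5-methylphenyl]-1-(2,6-dimethoxyphenyl)-1-hydroxy-4-methoxy-7-(methoxymethoxy)-5-methyl-1H-inden-3-yl}-N,4-dimethylbenzenesulfonamide
Product: 21 acredinone A, via bis-MOM hydroxyindanone 19 (not isolated), via bis-MOM acredinone A 20 (not isolated)
Conditions: 6 M aq. HCl, THF, 50 °C
Reagents that add atoms: water, O
Why: Acid hydrolysis of the ene-sulfonamide (protonation at the aryl-bearing enamide carbon, addition of water to the N-sulfonyliminium ion and loss of N-methyl tosylamide) should give the β-hydroxy ketone 19, whose tertiary benzylic hydroxyl group is lost by acid-catalysed β-elimination to the conjugated indenone 20 (net 1,3-carbonyl transposition), and the same acid hydrolyses both MOM acetals; the order of these events does not change the outcome.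

Compound list
1 | 4-methoxy-3-methylphenol | COc1ccc(O)cc1C | starting material
2 | 1-methoxy-4-(methoxymethoxy)-2-methylbenzene | COCOc1ccc(OC)c(C)c1 | intermediate
3 | 2,6-dimethoxybenzoyl chloride | COc1cccc(OC)c1C(Cl)=O | starting material
4 | [5-methoxy-2-(methoxymethoxy)-4-methylphenyl]lithium | COCOc1c([Li])cc(OC)c(C)c1 | intermediate (not isolated)
5 | (2,6-dimethoxyphenyl)[5-methoxy-2-(methoxymethoxy)-4-methylphenyl]methanone | COCOc1cc(C)c(OC)cc1C(=O)c1c(OC)cccc1OC | intermediate
6 | chloromagnesium 2-(hydroxymethyl)-4-methoxy-5-methylphenolate | COc1cc(CO)c(O[Mg]Cl)cc1C | intermediate (not isolated)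
7 | 2-hydroxy-5-methoxy-4-methylbenzaldehyde | COc1cc(C=O)c(O)cc1C | intermediate
8 | 5-methoxy-2-(methoxymethoxy)-4-methylbenzaldehyde | COCOc1cc(C)c(OC)cc1C=O | intermediate
9 | lithium {[2-(dimethylamino)ethyl](methyl)amino}[5-methoxy-2-(methoxymethoxy)-4-methylphenyl]methanolate, racemic | COCOc1cc(C)c(OC)cc1C(O[Li])N(C)CCN(C)C | intermediate (not isolated)
10 | ring-lithiated derivative of 9, lithium on the ring carbon between the aminal-bearing carbon and the OMe-bearing carbon, racemic | COCOc1cc(C)c(OC)c([Li])c1C(O[Li])N(C)CCN(C)C | intermediate (not isolated)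
11 | 2-iodo-3-methoxy-6-(methoxymethoxy)-4-methylbenzaldehyde | COCOc1cc(C)c(OC)c(I)c1C=O | intermediate
12 | 1,3-dimethoxybenzene | COc1cccc(OC)c1 | starting material
13 | (2,6-dimethoxyphenyl)lithium | COc1cccc(OC)c1[Li] | intermediate (not isolated)
14 | rac-(2,6-dimethoxyphenyl)[2-iodo-3-methoxy-6-(methoxymethoxy)-4-methylphenyl]methanol | COCOc1cc(C)c(OC)c(I)c1C(O)c1c(OC)cccc1OC | intermediate
15 | (2,6-dimethoxyphenyl)[2-iodo-3-methoxy-6-(methoxymethoxy)-4-methylphenyl]methanone | COCOc1cc(C)c(OC)c(I)c1C(=O)c1c(OC)cccc1OC | intermediate
16 | N-ethynyl-N,4-dimethylbenzenesulfonamide | C#CN(C)S(=O)(=O)c1ccc(C)cc1 | starting material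
17 | N-{[2-(2,6-dimethoxybenzoyl)-6-methoxy-3-(methoxymethoxy)-5-methylphenyl]ethynyl}-N,4-dimethylbenzenesulfonamide | COCOc1cc(C)c(OC)c(C#CN(C)S(=O)(=O)c2ccc(C)cc2)c1C(=O)c1c(OC)cccc1OC | intermediate
18 | rac-N-{2-[2-(2,6-dimethoxybenzoyl)-6-methoxy-3-(methoxymethoxy)-5-methylphenyl]-1-(2,6-dimethoxyphenyl)-1-hydroxy-4-methoxy-7-(methoxymethoxy)-5-methyl-1H-inden-3-yl}-N,4-dimethylbenzenesulfonamide (racemic at the carbinol carbon) | COCOc1cc(C)c(OC)c2c1C(O)(c1c(OC)cccc1OC)C(=C2N(C)S(=O)(=O)c1ccc(C)cc1)c1c(OC)c(C)cc(OCOC)c1C(=O)c1c(OC)cccc1OC | intermediate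
19 | 2-[2-(2,6-dimethoxybenzoyl)-6-methoxy-3-(methoxymethoxy)-5-methylphenyl]-3-(2,6-dimethoxyphenyl)-3-hydroxy-7-methoxy-4-(methoxymethoxy)-6-methyl-2,3-dihydro-1H-inden-1-one (bis-MOM hydroxyindanone, racemic mixture of diastereomers) | COc1cccc(OC)c1C(=O)c1c(OCOC)cc(C)c(OC)c1C1C(O)(c2c(OC)cccc2OC)c2c(OCOC)cc(C)c(OC)c2C1=O | intermediate (not isolated)
20 | 2-[2-(2,6-dimethoxybenzoyl)-6-methoxy-3-(methoxymethoxy)-5-methylphenyl]-3-(2,6-dimethoxyphenyl)-7-methoxy-4-(methoxymethoxy)-6-methyl-1H-inden-1-one (bis-MOM acredinone A) | COc1cccc(OC)c1C(=O)c1c(OCOC)cc(C)c(OC)c1C1=C(c2c(OC)cccc2OC)c2c(OCOC)cc(C)c(OC)c2C1=O | intermediate (not isolated)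
21 | acredinone A, 2-[2-(2,6-dimethoxybenzoyl)-3-hydroxy-6-methoxy-5-methylphenyl]-3-(2,6-dimethoxyphenyl)-4-hydroxy-7-methoxy-6-methyl-1H-inden-1-one | COc1cccc(OC)c1C(=O)c1c(O)cc(C)c(OC)c1C1=C(c2c(OC)cccc2OC)c2c(O)cc(C)c(OC)c2C1=O | target

Total step count: 10. Longest linear sequence: 8 steps (steps 3, 4, 5, 6, 7, 8, 9, 10); steps 1 and 2 form the two-step branch to benzophenone 5.

Steps most likely to fail

Step 9 (labelled step). What may go wrong: C–H rhodation at the carbon flanked by OMe and the twisted aroyl group may be too slow. The alkenyl–rhodium intermediate may be protonated before it adds to the congested ketone. Insertion may take the opposite orientation through chelation by the sulfonyl group. The ynamide may be hydrated by the Lewis-acidic medium, or its own ortho ketone oxygen may attack the activated alkyne and cyclise it. The fallback uses known chemistry and makes the two bonds one after the other. It sets out from iodide 15: a double Stille coupling of two equivalents of 15 with Bu3SnC≡CSnBu3 (Pd(PPh3)4, toluene, 100 °C) should give, through the mono-coupled alkynylstannane F1, the symmetric bis(aroylaryl)ethyne F2, which makes the C-1–C-7a bond. Carbonyl-assisted hydration of the alkyne (Ph3PAuNTf2, wet 1,4-dioxane, 80 °C) should give the aryl benzyl ketone F3, a single compound whichever alkyne carbon is oxygenated because F2 is symmetric. Aqueous HCl in THF at 50 °C should then bring about the intramolecular aldol addition of the benzylic CH2 group onto the neighbouring diaryl ketone (C-2–C-3 bond). The fallback thereby comes back to the route at hydroxyindanone 19, which the same acid should carry on through 20 to target 21.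

Step 8. What may go wrong: slow oxidative addition and transmetalation at the doubly ortho-substituted iodide would let the terminal ynamide be consumed by oxidative homocoupling or hydration. The fallback forms the C–N bond last instead of coupling a preformed ynamide. It sets out from iodide 15: Sonogashira coupling with ethynyltrimethylsilane (PdCl2(PPh3)2, CuI, Et3N, 60 °C; this robust alkyne can be used in large excess) should give the silylalkyne F4, and K2CO3 in MeOH the terminal alkyne F5. Copper-catalysed aerobic oxidative N-alkynylation of N,4-dimethylbenzenesulfonamide with F5 (CuCl2, pyridine, Na2CO3, O2, toluene, 70 °C) then comes back to the route at ynamide 17.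

Step 5. What may go wrong: lithiation may compete at the ring carbon between OMOM and methyl or at the benzylic methyl group, or n-BuLi may add to aldehyde released from an incompletely formed amino alkoxide. The fallback replaces the lithiation logic by catalytic C–H functionalisation of the finished ketone. It sets out from benzophenone 5: ketone-directed iridium-catalysed ortho C–H borylation ([Ir(OMe)(cod)]2, AsPh3, B2pin2, octane, 120 °C) should give the ortho-boronate F6, and iododeboronation (NaI, TsNClNa, aqueous THF, rt) comes back to the route at iodide 15, by-passing 7, 8, 11 and 14.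

Further compounds
F1 | step 9 | (2,6-dimethoxyphenyl){3-methoxy-6-(methoxymethoxy)-4-methyl-2-[(tributylstannyl)ethynyl]phenyl}methanone | COCOc1cc(C)c(OC)c(C#C[Sn](CCCC)(CCCC)CCCC)c1C(=O)c1c(OC)cccc1OC
F2 | step 9 | 1,2-bis[2-(2,6-dimethoxybenzoyl)-6-methoxy-3-(methoxymethoxy)-5-methylphenyl]ethyne | COCOc1cc(C)c(OC)c(C#Cc2c(OC)c(C)cc(OCOC)c2C(=O)c2c(OC)cccc2OC)c1C(=O)c1c(OC)cccc1OC
F3 | step 9 | 1,2-bis[2-(2,6-dimethoxybenzoyl)-6-methoxy-3-(methoxymethoxy)-5-methylphenyl]ethan-1-one | O=C(Cc1c(OC)c(C)cc(OCOC)c1C(=O)c1c(OC)cccc1OC)c1c(OC)c(C)cc(OCOC)c1C(=O)c1c(OC)cccc1OC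
F4 | step 8 | (2,6-dimethoxyphenyl){3-methoxy-6-(methoxymethoxy)-4-methyl-2-[(trimethylsilyl)ethynyl]phenyl}methanone | COCOc1cc(C)c(OC)c(C#C[Si](C)(C)C)c1C(=O)c1c(OC)cccc1OC
F5 | step 8 | (2,6-dimethoxyphenyl)[2-ethynyl-3-methoxy-6-(methoxymethoxy)-4-methylphenyl]methanone | COCOc1cc(C)c(OC)c(C#C)c1C(=O)c1c(OC)cccc1OC
F6 | step 5 | (2,6-dimethoxyphenyl)[3-methoxy-6-(methoxymethoxy)-4-methyl-2-(4,4,5,5-tetramethyl-1,3,2-dioxaborolan-2-yl)phenyl]methanone | COCOc1cc(C)c(OC)c(B2OC(C)(C)C(C)(C)O2)c1C(=O)c1c(OC)cccc1OC
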